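A direct plan would couple 4-bromo-3-hydroxybenzaldehyde A1 with an isopropenylboron reagent to give styrene A2, hydroxylate its allylic methyl group with SeO2/t-BuOOH to allylic alcohol A3, acylate both hydroxyls to diester alkene A4, and close the oxirane last by a catalytic asymmetric epoxidation (non-heme iron catalyst, H2O2).
Its weakest steps would be:
- The final enantioselective epoxidation of A4: the only stereocentre, a quaternary one, would be set in the last step on an alkene class with no proven catalyst, with peroxide beside a free aldehyde, and with no later chance to raise the enantiomeric purity.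
- The SeO2 allylic hydroxylation of A2: it would have to be stopped at partial conversion on a free phenol-aldehyde to avoid the enal, and it builds the oxidation level of the C3 unit only after the C–C bond is made.
- The order of events: three steps would only build an achiral alkene, and the two isovalerate groups would play no part in stereocontrol.

**Retrosynthetic overview**
- The oxirane carbon C2 carries the benzene ring and two CH2–O arms (the ring CH2–O and the exocyclic CH2–O–isovaleryl), so the target is a desymmetrised, dehydrated 2-arylglycerol.
- Disconnections: the oxirane O–CH2 bond (closure of the tertiary oxygen onto a primary mesylate, last); the isovalerate on the pro-R arm, installed by catalyst-controlled acylation of an achiral tetraol, which fixes C2 without touching any bond at C2; and the aryl–C2 bond, made by convergent union of an aryllithium with 2,2-dimethyl-1,3-dioxan-5-one at the fully substituted carbon.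
- Ring order: the benzene ring is bought; the oxirane closes last by C–O displacement at CH2, not by oxygen transfer to an alkene.
- The design uses no alkene, no allylic oxidation and no oxidant near the aldehyde; the C3 unit arrives fully oxygenated, and the target's own acyl groups are the desymmetrising reagent.

Key step: step 3

Assumption: with the (R,R)-ligand the copper catalyst is taken to acylate the pro-R hydroxymethyl arm; the sense would be checked on 9, and the equally available (S,S)-ligand would be used if it were opposite.

**Step 1**
Reactants: 1 4-bromo-3-hydroxybenzaldehyde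
Product: 2 2-bromo-5-(1,3-dioxolan-2-yl)phenol
Conditions: ethylene glycol (3 equiv), TsOH·H2O (2 mol%), toluene, reflux, Dean–Stark
Reagents that add atoms: ethylene glycol, OCCO
Why: Acid-catalysed acetalisation with azeotropic removal of water masks the aldehyde against the organolithium of the next step and leaves the phenol free; no stereocentre is formed.

**Step 2**
Reactants: 2 2-bromo-5-(1,3-dioxolan-2-yl)phenol; 3 2,2-dimethyl-1,3-dioxan-5-one
Product: 6 3-hydroxy-4-(1,2,3-trihydroxypropan-2-yl)benzaldehyde, via dilithiated phenoxide 4 (not isolated), via acetonide adduct 5 (not isolated)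
Conditions: n-BuLi (2.2 equiv), THF, −78 °C; 3 (1.3 equiv), −78 → 0 °C; then 2 M aq. HCl, 23 °C
Reagents that add atoms: 2,2-dimethyl-1,3-dioxan-5-one (compound 3), CC1(C)OCC(=O)CO1; water, O (oxygen of the regenerated formyl group); n-butyllithium, [Li]CCCC (lithium of 4 only)
Why: Deprotonation of the phenol and bromine–lithium exchange give the ortho-lithiated phenoxide 4, whose 1,2-addition to the electrophilic dialkoxy ketone 3 forms the aryl–C2 bond at the fully substituted carbon, and aqueous acid then hydrolyses the acetonide and the dioxolane of 5 together; C2 of 6 carries two identical CH2OH arms, so no stereocentre exists yet.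

**Step 3**
Reactants: 6 3-hydroxy-4-(1,2,3-trihydroxypropan-2-yl)benzaldehyde; 7 3-methylbutanoyl chloride
Product: 9 (2R)-2-[4-formyl-2-(3-methylbutanoyloxy)phenyl]-2,3-dihydroxypropyl 3-methylbutanoate, via aryl ester triol 8 (not isolated)
Conditions: Et3N (2.4 equiv), 7 (1.0 equiv), THF, −40 °C; then CuCl2 (10 mol%), (R,R)-2,2'-(propane-2,2-diyl)bis(4-phenyl-4,5-dihydrooxazole) (11 mol%), 7 (1.1 equiv, slow addition), −20 °C; pH 7 buffer work-up, crude 9 used at once
Reagents that add atoms: 3-methylbutanoyl chloride (compound 7), CC(C)CC(Cl)=O
Why: The phenol, by far the most acidic hydroxyl, is acylated first as its ammonium phenoxide and gives aryl ester 8 with no stereochemical consequence. The divalent copper bis(oxazoline) complex then binds 8 as a five-membered chelate through the tertiary hydroxyl and one primary hydroxyl, which acidifies that primary OH so that Et3N deprotonates it and the copper alkoxide is acylated by 7. The closest known reaction type is the copper bis(oxazoline)-catalysed desymmetrising monobenzoylation of 2-substituted glycerols and the related monoacylation of 1,2-diols; the change here is an aliphatic acyl chloride, added slowly at low temperature to hold down ketene-derived background acylation. No ring is closed; the quaternary stereocentre C2 arises without any bond at C2 being made or broken, because the phenyl groups of the (R,R)-ligand decide which of the two enantiotopic CH2OH arms sits in the reactive chelate position (pro-R arm acylated, giving (R)-9). The step needs phenol before alcohol (secured by acidity), primary before tertiary hydroxyl (sterics) and mono- before bis-acylation of the arms, and the slower second acylation should consume mainly the minor enantiomer of 9 and so raise its enantiomeric purity.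

**Step 4**
Reactants: 9 (2R)-2-[4-formyl-2-(3-methylbutanoyloxy)phenyl]-2,3-dihydroxypropyl 3-methylbutanoate
Product: 11 [(2R)-2-[4-formyl-2-(3-methylbutanoyloxy)phenyl]oxiran-2-yl]methyl 3-methylbutanoate, via primary mesylate 10 (not isolated)
Conditions: MsCl (1.1 equiv), Et3N (1.5 equiv), CH2Cl2, −20 °C; then DBU (2.0 equiv), 0 → 23 °C; Et3N-deactivated silica
Reagents that add atoms: methanesulfonyl chloride, CS(=O)(=O)Cl (mesyl group of 10 only, lost on ring closure)
Why: Sulfonylation picks the primary hydroxyl of 9 over the hindered tertiary one, and the tertiary alkoxide formed with DBU displaces the mesylate in an intramolecular Williamson (3-exo-tet) closure that makes the oxirane O–CH2 bond; no bond at C2 is touched, so the configuration from step 3 is carried into the (R)-oxirane, and the ester on the other arm rules out the Payne rearrangement of a free 2-arylglycidol.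

**Compound list**
1 | 4-bromo-3-hydroxybenzaldehyde | O=Cc1ccc(Br)c(O)c1 | starting material
2 | 2-bromo-5-(1,3-dioxolan-2-yl)phenol | Oc1cc(C2OCCO2)ccc1Br | intermediate
3 | 2,2-dimethyl-1,3-dioxan-5-one | CC1(C)OCC(=O)CO1 | starting material
4 | lithium 5-(1,3-dioxolan-2-yl)-2-lithiophenoxide | [Li]Oc1cc(C2OCCO2)ccc1[Li] | intermediate
5 | 5-[4-(1,3-dioxolan-2-yl)-2-hydroxyphenyl]-2,2-dimethyl-1,3-dioxan-5-ol | CC1(C)OCC(O)(CO1)c1ccc(C2OCCO2)cc1O | intermediate
6 | 3-hydroxy-4-(1,2,3-trihydroxypropan-2-yl)benzaldehyde | O=Cc1ccc(C(O)(CO)CO)c(O)c1 | intermediate
7 | 3-methylbutanoyl chloride | CC(C)CC(Cl)=O | starting material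
8 | 5-formyl-2-(1,2,3-trihydroxypropan-2-yl)phenyl 3-methylbutanoate | CC(C)CC(=O)Oc1cc(C=O)ccc1C(O)(CO)CO | intermediate
9 | (2R)-2-[4-formyl-2-(3-methylbutanoyloxy)phenyl]-2,3-dihydroxypropyl 3-methylbutanoate | CC(C)CC(=O)OC[C@@](O)(c1ccc(C=O)cc1OC(=O)CC(C)C)CO | intermediate
10 | (2S)-2-[4-formyl-2-(3-methylbutanoyloxy)phenyl]-2-hydroxy-3-(methanesulfonyloxy)propyl 3-methylbutanoate | CC(C)CC(=O)OC[C@@](O)(c1ccc(C=O)cc1OC(=O)CC(C)C)COS(C)(=O)=O | intermediate
11 | [(2R)-2-[4-formyl-2-(3-methylbutanoyloxy)phenyl]oxiran-2-yl]methyl 3-methylbutanoate | CC(C)CC(=O)OC[C@@]1(c2ccc(C=O)cc2OC(=O)CC(C)C)CO1 | target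

Total step count: 4. Longest linear sequence: 4.

**Steps most likely to fail**

Step 3. Discrimination between the two hydroxymethyl arms may be poor with the aliphatic acyl chloride. Possible causes are uncatalysed or ketene-mediated background acylation, migration of the aryl ester of 8 onto a neighbouring hydroxyl, and a 1,3-acyl shift in 9 during work-up. The fallback would set the stereocentre with an enzyme on the phenol-free tetraol. It sets out from 6: an immobilised lipase (Candida antarctica lipase B or Burkholderia cepacia lipase, chosen by screening for pro-R selectivity) with 3-methylbutanoic anhydride in THF/t-BuOMe at 23 °C should give (2R)-2-(4-formyl-2-hydroxyphenyl)-2,3-dihydroxypropyl 3-methylbutanoate F3. The phenol of F3 would then be acylated as its phenoxide (7, 1.0 equiv, K2CO3, acetone, 0 °C), which comes back to the route at 9.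

Step 4. Acyl transfer from the aryl ester (or the primary ester) to the tertiary alkoxide may compete with three-membered ring closure, and the freed phenoxide could then attack the mesylate-bearing carbon. The fallback avoids both the sulfonate and a discrete alkoxide. It sets out from 9: a Mitsunobu-type cyclodehydration of the 1,2-diol (PPh3, diisopropyl azodicarboxylate, toluene, 0 → 80 °C) would activate the primary oxygen as an alkoxyphosphonium ion, which the neighbouring tertiary hydroxyl displaces under near-neutral conditions. It comes back to the route directly at 11.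

Step 2. The basic dilithiated phenoxide may enolise ketone 3 instead of adding to its carbonyl group, returning debrominated acetal after work-up. The fallback uses a non-enolisable electrophile at the ester oxidation level. It sets out from 4: addition to diethyl 2-oxopropanedioate (THF, −78 °C) should give diethyl 2-[4-(1,3-dioxolan-2-yl)-2-hydroxyphenyl]-2-hydroxypropanedioate F1. Reduction with LiAlH4 (THF, 0 °C) would give 2-[4-(1,3-dioxolan-2-yl)-2-hydroxyphenyl]propane-1,2,3-triol F2, and 1 M aq. HCl would release the aldehyde, which comes back to the route at 6.

**Further compounds**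
F1 | step 2 | diethyl 2-[4-(1,3-dioxolan-2-yl)-2-hydroxyphenyl]-2-hydroxypropanedioate | CCOC(=O)C(O)(C(=O)OCC)c1ccc(C2OCCO2)cc1O
F2 | step 2 | 2-[4-(1,3-dioxolan-2-yl)-2-hydroxyphenyl]propane-1,2,3-triol | OCC(O)(CO)c1ccc(C2OCCO2)cc1O
F3 | step 3 | (2R)-2-(4-formyl-2-hydroxyphenyl)-2,3-dihydroxypropyl 3-methylbutanoate | CC(C)CC(=O)OC[C@@](O)(c1ccc(C=O)cc1O)CO
F0 | step 4 | none | none
A1 | direct plan | 4-bromo-3-hydroxybenzaldehyde | O=Cc1ccc(Br)c(O)c1
A2 | direct plan | 3-hydroxy-4-(prop-1-en-2-yl)benzaldehyde | CC(=C)c1ccc(C=O)cc1O
A3 | direct plan | 3-hydroxy-4-(3-hydroxyprop-1-en-2-yl)benzaldehyde | C=C(CO)c1ccc(C=O)cc1O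
A4 | direct plan | 2-[4-formyl-2-(3-methylbutanoyloxy)phenyl]prop-2-en-1-yl 3-methylbutanoate | CC(C)CC(=O)OCC(=C)c1ccc(C=O)cc1OC(=O)CC(C)C
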